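## Retrosynthetic overview

1. The target comes from senecioylation and desilylation of an epoxy alcohol. Its oxirane (second ring) is made by hydroxyl-directed asymmetric epoxidation of the 6E olefin of a macrocyclic bis-allylic alcohol.
2. The bis-allylic alcohol comes from a 1,3-oxygen transposition (nucleophilic epoxidation, then Wharton reaction) of a macrocyclic C10 dienone.
3. The eleven-membered carbocycle (first ring) is closed at C1–C11: the C10=C11 enolate π-bond attacks an allyl-cation equivalent at C1–C3 (π-allylpalladium from a vinyl oxirane). This is the laboratory counterpart of the 1,11-cyclization of geranylgeranyl diphosphate; it sets quaternary C11 and unveils the C3 CH2O group.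
4. The acyclic C20 chain comes from aldol condensation of two monoterpene halves, myrcene (C1–C8) and dihydromyrcene (C9–C16).

Numbering: biogenetic numbering is used throughout. C1–C11 are the ring carbons (C1 = ring CH2 next to quaternary C11; C3 carries CH2O; C7 carries the ring methyl; C8 carries the ester oxygen). C12–C16 are the side chain (C14 carbinol, C15=C16 isopropenyl). Target = (2E,6S,7R,8R,9E,11S,14S).

Assumption: the (S)-ligand in step 8 is taken to give 11S; if the product proves to be 11R, the (R)-ligand is used and nothing else changes.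

## Route

Step 1
Reactants: 1 myrcene (7-methyl-3-methylideneocta-1,6-diene)
Product: 2 (2E)-2-methyl-6-methylideneocta-2,7-dienal
Conditions: SeO2 (1 equiv), 95% EtOH, reflux
Reagents that add atoms: selenium dioxide, O=[Se]=O
Why: Riley allylic oxidation (ene reaction, then [2,3]-sigmatropic shift) attacks only the E-methyl of the trisubstituted olefin, giving the (E)-enal and leaving the conjugated diene untouched.

Step 2
Reactants: 2 (2E)-2-methyl-6-methylideneocta-2,7-dienal
Product: 4 (2E)-5-(2-ethenyloxiran-2-yl)-2-methylpent-2-enal (racemic), via bromohydrin 3 (not isolated)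
Conditions: NBS, DME/H2O, 0 °C; then K2CO3, MeOH, 0 °C to rt
Reagents that add atoms: water, O (N-bromosuccinimide, O=C1CCC(=O)N1Br, supplies only the bromine of 3, which leaves again)
Why: Bromohydrin formation goes at the diene and not at the electron-poor enal olefin, with bromine on the methylidene carbon and water on the tertiary allylic carbon (Markovnikov, as with isoprene), and base closes the oxirane by intramolecular Williamson reaction; the oxirane carbon is racemic and is erased in step 8.

Step 3
Reactants: 5 dihydromyrcene (racemic 3,7-dimethylocta-1,6-diene)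
Product: 6 (3S)-2,2-dimethyl-3-(3-methylpent-4-en-1-yl)oxirane
Conditions: ent-Shi ketone (enantiomer of the D-fructose-derived ketone, 0.3 equiv), Oxone (2KHSO5·KHSO4·K2SO4), K2CO3, Bu4NHSO4, MeCN/dimethoxymethane/aqueous Na2B4O7 buffer, 0 °C
Reagents that add atoms: potassium peroxymonosulfate, [K+].[O-]S(=O)(=O)OO
Why: Shi asymmetric epoxidation (chiral dioxirane, spiro transition state) takes the electron-rich trisubstituted olefin and ignores the monosubstituted vinyl group, and the ent-ketone delivers oxygen to the face that makes the oxirane CH carbon (future C14) S.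

Step 4
Reactants: 6 (3S)-2,2-dimethyl-3-(3-methylpent-4-en-1-yl)oxirane
Product: 7 tert-butyl{[(3S)-2,6-dimethylocta-1,7-dien-3-yl]oxy}dimethylsilane
Conditions: TBSOTf, DBU, toluene, −78 to 0 °C
Reagents that add atoms: tert-butyldimethylsilyl triflate, CC(C)(C)[Si](C)(C)OS(=O)(=O)C(F)(F)F
Why: Silyl-triflate-mediated isomerization of an epoxide to an allylic silyl ether (Noyori type) opens the O-silylated oxirane at the tertiary carbon and DBU removes a methyl proton, so the C14–O bond is never broken and the S configuration is kept.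

Step 5
Reactants: 7 tert-butyl{[(3S)-2,6-dimethylocta-1,7-dien-3-yl]oxy}dimethylsilane
Product: 8 (6S)-6-[(tert-butyldimethylsilyl)oxy]-3,7-dimethyloct-7-en-2-one
Conditions: PdCl2 (10 mol %), CuCl, O2 (1 atm), DMF/H2O 7:1, rt
Reagents that add atoms: water, O
Why: Tsuji–Wacker oxidation is Markovnikov-selective for the monosubstituted vinyl group over the 1,1-disubstituted, allylically oxygenated isopropenyl group and gives the methyl ketone without touching C14.

Step 6
Reactants: 8 (6S)-6-[(tert-butyldimethylsilyl)oxy]-3,7-dimethyloct-7-en-2-one; 4 (2E)-5-(2-ethenyloxiran-2-yl)-2-methylpent-2-enal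
Product: 12 acyclic trienone (3S,8E,10E)-3-[(tert-butyldimethylsilyl)oxy]-13-(2-ethenyloxiran-2-yl)-2,6,10-trimethyltrideca-1,8,10-trien-7-one, via lithium enolate 9 (not isolated), via lithium aldolate 10 (not isolated), via aldol mesylate 11 (not isolated)
Conditions: LiN(iPr)2, THF, −78 °C; 4, −78 °C; MsCl, −78 to 0 °C; DBU, 0 °C to rt
Reagents that add atoms: none
Why: Directed aldol addition of the kinetic methyl-side enolate to the enal carbonyl, then E1cB loss of mesylate, gives the thermodynamically preferred (E,E)-dienone; no stereocenter of the target is set (C11 is 1:1 here and is erased in step 7).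

Step 7
Reactants: 12 acyclic trienone
Product: 14 silyl enol ether (3S,8E,10E)-3,7-bis[(tert-butyldimethylsilyl)oxy]-13-(2-ethenyloxiran-2-yl)-2,6,10-trimethyltrideca-1,6,8,10-tetraene (6E/6Z mixture), via lithium dienolate 13 (not isolated)
Conditions: LiN(iPr)2, THF, −78 °C; TBSCl, DMPU, −78 to 0 °C
Reagents that add atoms: tert-butyldimethylsilyl chloride, CC(C)(C)[Si](C)(C)Cl
Why: Kinetic deprotonation can only take the methine proton at C11 next to the carbonyl (C9 is vinylic), and O-silylation gives the cross-conjugated silyl enol ether regiospecifically.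

Step 8
Reactants: 14 silyl enol ether
Product: 17 macrocyclic dienone (2E,6E,8E,11S)-3-{[(tert-butyldimethylsilyl)oxy]methyl}-11-[(3S)-3-[(tert-butyldimethylsilyl)oxy]-4-methylpent-4-en-1-yl]-7,11-dimethylcycloundeca-2,6,8-trien-10-one, via allylpalladium alkoxide 15 (not isolated), via allylpalladium enolate 16 (not isolated)
Conditions: Pd2(dba)3 (5 mol %), (S)-t-BuPHOX (12.5 mol %), Bu4N[Ph3SiF2] (5 mol %), toluene, 40 °C, 14 added by syringe pump (final 2 mM)
Reagents that add atoms: none
Why: Proposed new method: zerovalent palladium opens the vinyl oxirane (the allyl-cation equivalent of diphosphate ionization) to the π-allylpalladium alkoxide 15, the alkoxide takes the silyl group from the enol ether to give the palladium-bound tetrasubstituted enolate 16, and C11 then bonds to the unhindered terminus C1 because attack at C3 would join two fully substituted carbons in a nine-membered ring; the PHOX-bound palladium enolate is expected to equilibrate its E/Z forms before inner-sphere C–C bond formation, so the ligand sets quaternary C11 (S), and the oxygen-bearing arm sits syn on the allyl unit (as with isoprene monoxide) so that C1 and C4 end up cis (2E); the closest known reactions are the alkoxide-triggered Tsuji–Trost allylation of silyl enol ethers (known for eleven-membered α-quaternary ketones), vinyl-oxirane macrocyclizations under neutral conditions, and enantioselective palladium-enolate allylations of acyclic tetrasubstituted enolates.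

Step 9
Reactants: 17 macrocyclic dienone
Product: 18 epoxy ketone (2E,6E,8S,9R,11S)-8,9-epoxy-3-{[(tert-butyldimethylsilyl)oxy]methyl}-11-[(3S)-3-[(tert-butyldimethylsilyl)oxy]-4-methylpent-4-en-1-yl]-7,11-dimethylcycloundeca-2,6-dien-10-one
Conditions: poly-L-leucine, urea·H2O2, DBU, THF, rt
Reagents that add atoms: hydrogen peroxide (as its urea adduct), OO
Why: Juliá–Colonna asymmetric nucleophilic epoxidation (Weitz–Scheffer addition of hydroperoxide inside the polypeptide helix) attacks the only enone olefin, C8=C9, of this non-enolizable ketone and, by analogy with chalcone giving the (αR,βS)-epoxide, sets C8 by reagent control (S here, which becomes the 8R carbinol).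

Step 10
Reactants: 18 epoxy ketone
Product: 20 bis-allylic alcohol (2E,6E,8R,9E,11S)-3-{[(tert-butyldimethylsilyl)oxy]methyl}-11-[(3S)-3-[(tert-butyldimethylsilyl)oxy]-4-methylpent-4-en-1-yl]-7,11-dimethylcycloundeca-2,6,9-trien-8-ol, via epoxy hydrazone 19 (not isolated)
Conditions: N2H4·H2O, AcOH (cat.), MeOH, 0 °C to rt
Reagents that add atoms: none
Why: Wharton transposition: the hydrazone opens the oxirane to an alkenyl diazene that loses N2, which moves the double bond to C9=C10 (E, since Z would put C8 cis to quaternary C11) and leaves the C8–O bond and its configuration untouched.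

Step 11
Reactants: 20 bis-allylic alcohol
Product: 21 epoxy alcohol (2E,6S,7S,8R,9E,11S)-6,7-epoxy-3-{[(tert-butyldimethylsilyl)oxy]methyl}-11-[(3S)-3-[(tert-butyldimethylsilyl)oxy]-4-methylpent-4-en-1-yl]-7,11-dimethylcycloundeca-2,9-dien-8-ol
Conditions: Ti(OiPr)4 (0.2 equiv), diisopropyl tartrate (0.26 equiv, enantiomer chosen for the 6S configuration), t-BuOOH, 4 Å molecular sieves, CH2Cl2, −20 °C
Reagents that add atoms: tert-butyl hydroperoxide, CC(C)(C)OO
Why: Sharpless asymmetric epoxidation in its matched kinetic-resolution mode: with the chosen tartrate the 8R carbinol is the fast-reacting configuration for the C6=C7 olefin and oxygen is delivered to give the (6S,7S)-oxirane, while the C9=C10 olefin is mismatched and hindered and the silylated allylic ethers are not directed.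

Step 12
Reactants: 21 epoxy alcohol; 22 3-methylbut-2-enoyl chloride
Product: 23 bis-silyl ether of the target (8-O-senecioyl derivative of 21)
Conditions: pyridine, DMAP (cat.), CH2Cl2, 0 °C
Reagents that add atoms: none
Why: DMAP-catalysed acylation of the only free hydroxyl, with pyridine instead of a trialkylamine to avoid ketene formation and deconjugation of the senecioyl group; no stereocenter is touched.

Step 13
Reactants: 23 bis-silyl ether of the target
Product: 24 target, (2E,6S,7R,8R,9E,11S)-6,7-epoxy-3-(hydroxymethyl)-11-[(3S)-3-hydroxy-4-methylpent-4-en-1-yl]-7,11-dimethylcycloundeca-2,9-dien-8-yl 3-methylbut-2-enoate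
Conditions: Bu4NF, AcOH (1:1), THF, 0 °C to rt
Reagents that add atoms: none
Why: Fluoride-mediated cleavage of both silyl ethers, buffered with acetic acid so that the enoate ester and the oxirane survive, gives the target with all five stereocenters unchanged.

## Compound list

1 | myrcene (7-methyl-3-methylideneocta-1,6-diene) | C=CC(=C)CCC=C(C)C | starting material
2 | (2E)-2-methyl-6-methylideneocta-2,7-dienal | O=C/C(C)=C/CCC(=C)C=C | intermediate
3 | (2E)-6-(bromomethyl)-6-hydroxy-2-methylocta-2,7-dienal (racemic bromohydrin, not isolated) | O=C/C(C)=C/CCC(O)(CBr)C=C | intermediate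
4 | (2E)-5-(2-ethenyloxiran-2-yl)-2-methylpent-2-enal (racemic) | O=C/C(C)=C/CCC1(C=C)CO1 | intermediate
5 | dihydromyrcene (racemic 3,7-dimethylocta-1,6-diene) | C=CC(C)CCC=C(C)C | starting material
6 | (3S)-2,2-dimethyl-3-(3-methylpent-4-en-1-yl)oxirane (1:1 at the methyl-bearing chain carbon) | CC1(C)O[C@H]1CCC(C)C=C | intermediate
7 | tert-butyl{[(3S)-2,6-dimethylocta-1,7-dien-3-yl]oxy}dimethylsilane | C=C(C)[C@@H](O[Si](C)(C)C(C)(C)C)CCC(C)C=C | intermediate
8 | (6S)-6-[(tert-butyldimethylsilyl)oxy]-3,7-dimethyloct-7-en-2-one | C=C(C)[C@@H](O[Si](C)(C)C(C)(C)C)CCC(C)C(C)=O | intermediate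
9 | lithium enolate of 8 on the methyl side (not isolated) | C=C(C)[C@@H](O[Si](C)(C)C(C)(C)C)CCC(C)C(=C)O[Li] | intermediate
10 | lithium aldolate from 9 and 4 (C8 epimers, not isolated) | C=C(C)[C@@H](O[Si](C)(C)C(C)(C)C)CCC(C)C(=O)CC(O[Li])/C(C)=C/CCC1(C=C)CO1 | intermediate
11 | aldol mesylate (not isolated) | C=C(C)[C@@H](O[Si](C)(C)C(C)(C)C)CCC(C)C(=O)CC(OS(C)(=O)=O)/C(C)=C/CCC1(C=C)CO1 | intermediate
12 | (3S,8E,10E)-3-[(tert-butyldimethylsilyl)oxy]-13-(2-ethenyloxiran-2-yl)-2,6,10-trimethyltrideca-1,8,10-trien-7-one | C=C(C)[C@@H](O[Si](C)(C)C(C)(C)C)CCC(C)C(=O)/C=C/C(C)=C/CCC1(C=C)CO1 | intermediate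
13 | lithium dienolate of 12 at C11 (E/Z mixture, not isolated) | C=C(C)[C@@H](O[Si](C)(C)C(C)(C)C)CCC(C)=C(O[Li])/C=C/C(C)=C/CCC1(C=C)CO1 | intermediate
14 | (3S,8E,10E)-3,7-bis[(tert-butyldimethylsilyl)oxy]-13-(2-ethenyloxiran-2-yl)-2,6,10-trimethyltrideca-1,6,8,10-tetraene (6E/6Z mixture) | C=C(C)[C@@H](O[Si](C)(C)C(C)(C)C)CCC(C)=C(O[Si](C)(C)C(C)(C)C)/C=C/C(C)=C/CCC1(C=C)CO1 | intermediate
15 | π-allylpalladium alkoxide zwitterion from 14 (ligand omitted, drawn as the η1-allyl form, not isolated) | C=C(C)[C@@H](O[Si](C)(C)C(C)(C)C)CCC(C)=C(O[Si](C)(C)C(C)(C)C)/C=C/C(C)=C/CC/C(C[O-])=C\C[Pd+] | intermediate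
16 | π-allylpalladium enolate after O-to-O silyl shift (ligand omitted, drawn as the η1-allyl form, not isolated) | C=C(C)[C@@H](O[Si](C)(C)C(C)(C)C)CCC(C)=C([O-])/C=C/C(C)=C/CC/C(CO[Si](C)(C)C(C)(C)C)=C\C[Pd+] | intermediate
17 | macrocyclic dienone (2E,6E,8E,11S,14S), C10 ketone, C3 CH2OTBS, C14 OTBS | C=C(C)[C@@H](O[Si](C)(C)C(C)(C)C)CC[C@]1(C)C(=O)/C=C/C(C)=C/CC/C(CO[Si](C)(C)C(C)(C)C)=C\C1 | intermediate
18 | 8,9-epoxy ketone (2E,6E,8S,9R,11S,14S) | C=C(C)[C@@H](O[Si](C)(C)C(C)(C)C)CC[C@]1(C)C(=O)[C@@H]2O[C@H]2/C(C)=C/CC/C(CO[Si](C)(C)C(C)(C)C)=C\C1 | intermediate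
19 | hydrazone of 18 (not isolated) | C=C(C)[C@@H](O[Si](C)(C)C(C)(C)C)CC[C@]1(C)C(=NN)[C@@H]2O[C@H]2/C(C)=C/CC/C(CO[Si](C)(C)C(C)(C)C)=C\C1 | intermediate
20 | bis-allylic alcohol (2E,6E,8R,9E,11S,14S) | C=C(C)[C@@H](O[Si](C)(C)C(C)(C)C)CC[C@]1(C)/C=C/[C@@H](O)/C(C)=C/CC/C(CO[Si](C)(C)C(C)(C)C)=C\C1 | intermediate
21 | 6,7-epoxy alcohol (2E,6S,7S,8R,9E,11S,14S) | C=C(C)[C@@H](O[Si](C)(C)C(C)(C)C)CC[C@]1(C)/C=C/[C@@H](O)[C@]2(C)O[C@H]2CC/C(CO[Si](C)(C)C(C)(C)C)=C\C1 | intermediate
22 | 3-methylbut-2-enoyl chloride (senecioyl chloride) | CC(C)=CC(=O)Cl | starting material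
23 | bis-TBS ether of the target (8-O-senecioate of 21) | C=C(C)[C@@H](O[Si](C)(C)C(C)(C)C)CC[C@]1(C)/C=C/[C@@H](OC(=O)C=C(C)C)[C@]2(C)O[C@H]2CC/C(CO[Si](C)(C)C(C)(C)C)=C\C1 | intermediate
24 | CNP0309478.3, (2E,6S,7R,8R,9E,11S)-6,7-epoxy-3-(hydroxymethyl)-11-[(3S)-3-hydroxy-4-methylpent-4-en-1-yl]-7,11-dimethylcycloundeca-2,9-dien-8-yl 3-methylbut-2-enoate | C=C(C)[C@@H](O)CC[C@]1(C)/C=C/[C@@H](OC(=O)C=C(C)C)[C@]2(C)O[C@H]2CC/C(CO)=C\C1 | target

## Count

Total steps: 13. Longest linear sequence: 11 steps (5 to 24, steps 3–13); the myrcene branch (steps 1–2) joins at step 6.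

## Three steps most likely to fail, each with a fallback

Step 8 (macrocyclization; control of C11, the C2=C3 geometry and the silyl shift are all unproven). If ligand control at C11 is poor or the closure stalls, set out from 12: deprotonate with LiN(iPr)2 to the lithium dienolate 13 and add it slowly to Pd(PPh3)4 in THF, a plain metal-enolate Tsuji–Trost closure without chiral ligand. The resulting macrocyclic lithium alkoxide F1 is trapped in the same flask with TBSCl to give 17 together with its C11 epimer F2. The pair is taken through step 9, and 18 is separated by chromatography from the epimeric epoxy ketone F3, since the reagent-set C8/C9 centers now sit two bonds from C11. The route is rejoined at 18.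

Step 9 (polypeptide-mediated epoxidation on a hindered macrocyclic dienone). If it is slow or unselective, set out from 17: Luche reduction (NaBH4, CeCl3·7H2O, MeOH) gives the C10 dienols F4 as both epimers. Sharpless epoxidation (Ti(OiPr)4, the diisopropyl tartrate enantiomer that delivers the 8S oxirane, t-BuOOH) then epoxidizes only the fast-reacting C10 epimer at C8=C9, from the face that gives 8S,9S, to give the epoxy alcohol F5; the unreacted epimer is oxidized back to 17 with MnO2. Dess–Martin oxidation of F5 gives 18, where the route is rejoined.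

Step 10 (Wharton reaction on a ketone flanked by a quaternary carbon; slow hydrazone formation, pyrazoline formation or some Z olefin are possible). Set out from 18: NaBH4 reduction gives the epoxy alcohols F6 (C10 epimers), and 1,1′-thiocarbonyldiimidazole converts them to the imidazolylthiocarbonates F7. Bu3SnH/AIBN in toluene at 80 °C generates the C10 radical, which opens the oxirane at C9–O to the E C9=C10 olefin and a C8 oxy radical that is reduced to the alcohol (epoxy-carbinyl radical transposition). This gives 20, where the route is rejoined.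

## Further compounds

F1 | step 8 | macrocyclic lithium alkoxide (both C11 epimers) | C=C(C)[C@@H](O[Si](C)(C)C(C)(C)C)CCC1(C)C(=O)/C=C/C(C)=C/CC/C(CO[Li])=C\C1
F2 | step 8 | C11 epimer of 17 (2E,6E,8E,11R,14S) | C=C(C)[C@@H](O[Si](C)(C)C(C)(C)C)CC[C@@]1(C)C(=O)/C=C/C(C)=C/CC/C(CO[Si](C)(C)C(C)(C)C)=C\C1
F3 | step 8 | C11 epimer of 18 (2E,6E,8S,9R,11R,14S) | C=C(C)[C@@H](O[Si](C)(C)C(C)(C)C)CC[C@@]1(C)C(=O)[C@@H]2O[C@H]2/C(C)=C/CC/C(CO[Si](C)(C)C(C)(C)C)=C\C1
F4 | step 9 | C10 dienols from 17 (both C10 epimers) | C=C(C)[C@@H](O[Si](C)(C)C(C)(C)C)CC[C@]1(C)C(O)/C=C/C(C)=C/CC/C(CO[Si](C)(C)C(C)(C)C)=C\C1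
F5 | step 9 | 8,9-epoxy-10-ol from the fast-reacting C10 epimer | C=C(C)[C@@H](O[Si](C)(C)C(C)(C)C)CC[C@]1(C)[C@@H](O)[C@@H]2O[C@H]2/C(C)=C/CC/C(CO[Si](C)(C)C(C)(C)C)=C\C1
F6 | step 10 | 8,9-epoxy-10-ols from 18 (both C10 epimers) | C=C(C)[C@@H](O[Si](C)(C)C(C)(C)C)CC[C@]1(C)C(O)[C@@H]2O[C@H]2/C(C)=C/CC/C(CO[Si](C)(C)C(C)(C)C)=C\C1
F7 | step 10 | O-(imidazol-1-ylthiocarbonyl) derivatives of F6 | C=C(C)[C@@H](O[Si](C)(C)C(C)(C)C)CC[C@]1(C)C(OC(=S)n3ccnc3)[C@@H]2O[C@H]2/C(C)=C/CC/C(CO[Si](C)(C)C(C)(C)C)=C\C1
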